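The data are simulated with made-up constants; the scatter is artificial.

4 questions stand on this flask, and one quantity serves them: how far the flask has run on a clock set by its catalyst.

| flask | solid substrate | catalyst | remark | time |
|---|---|---|---|---|
| theta | 0.16 M | 2.8 mol% | run made earlier |  |
| gamma | 0.16 M | 4.4 mol% | run made earlier |  |
| delta | 0.080 M | 2 mol% | run made earlier |  |
| flask | 0.16 M | 2 mol% |  | 3.0 d |

| run | time / h | target / % | isomer of the product / % |
|---|---|---|---|
| theta | 3.00 | 4.3 | 0.2 |
| theta | 6.00 | 11.2 | 1.2 |
| theta | 12.0 | 18.4 | 6.7 |
| theta | 25.0 | 28.0 | 24.4 |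
| theta | 40.0 | 31.3 | 49.4 |
| gamma | 8.00 | 16.3 | 6.9 |
| gamma | 15.0 | 25.4 | 20.6 |
| gamma | 25.0 | 31.1 | 45.1 |
| gamma | 30.0 | 29.6 | 56.1 |
| gamma | 40.0 | 22.0 | 71.0 |
| delta | 3.00 | 3.9 | 0 |
| delta | 6.00 | 8.8 | 0.8 |
| delta | 12.0 | 17.6 | 2.5 |
| delta | 25.0 | 33.1 | 8.9 |
| delta | 40.0 | 38.0 | 21.2 |

(readings scatter by 0.5 percentage points)

- ratio of target to isomer of the product at 2.5 h
- ratio of target to isomer of the product at 12 h
- ratio of target to isomer of the product at 3.0 d
- which of target and isomer of the product there is more of at 3.0 d

- solid substrate is a solid; its amount is given per volume of the solution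
- at the start none of the solid substrate is in solution

Theta and gamma hold the same solid substrate as this flask and more catalyst, and theta is the nearer in loading, but I lean on gamma for the end because its readings reach further on the clock set up below. Between middle readings, total product (target plus isomer) climbs 1.55 times as fast in gamma as in theta, and gamma holds 1.57 times the catalyst. Because the climb follows the catalyst, I treat dissolving as keeping pace and the catalysed step as the rate-limiting step while solid remains. At equal solid charge, more catalyst should then run the same curve sooner.

So I use the gamma clock t_g, a flask's age times its catalyst loading divided by gamma's loading: 32.7 h for this flask at 3.0 d.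

Theta tests it:

theta at 40.0 h: t_g = 25.5 h
target 31.3 %, isomer 49.4 %; gamma at 25.0 h: 31.1 %, 45.1 %

The clock holds to a few points. Gamma runs on to 40.0 h, where target has dropped to 22.0 %, but this flask stops earlier on the clock. Between gamma's last two readings I get:

target 27.5 %, isomer 60.2 %, ratio 0.458

At 12 h, theta's clock reads 8.57 h, and the same interpolation gives a ratio of 4.02. At 2.5 h the clock falls before theta's first reading, whose isomer, 0.2 %, lies under the scatter, so I commit to no figure there.

The forecast, holding that “time scales with catalyst”, gave 25, 4 and 0.43 with isomer of the product ahead, its last ratio lying below my 0.458.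

The flask gives 22.0, 3.66 and 0.406, with target at 25.8 % and isomer at 63.5 %.

    starting material + catalyst ⇌ target + catalyst, rate k1*[starting material]*[catalyst] forward; the back reaction follows from the equilibrium constant (K = 5.17, k = 18.1 L mol⁻¹ h⁻¹)
    target + catalyst ⇌ isomer of the product + catalyst, rate k2*[catalyst]*[target] forward; the back reaction follows from the equilibrium constant (K = 5.36, k = 14.7 L mol⁻¹ h⁻¹)
    solid substrate ⇌ starting material, rate k3*(cs3 - [starting material]) while solid is left; crystals form when [starting material] > cs3 (solubility = 0.0540 M, k = 0.793 h⁻¹)

At 0.490 d the flask makes target 2.58 times as fast as it uses it up, and at 3.00 d that figure is 0.506. Its target tops out at 1.99 d, or 21.7 h on the clock, and the end at 32.7 h lies past that. The neighbour flask with 0.5 mol% of catalyst reaches t_g = 8.18 h in the same 3.0 d, beside gamma's reading at 8.00 h with a ratio of 2.36, and it gives 2.20.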